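(The earlier runs and the new flask were computed with made-up constants, and the scatter is random.)

I decided to judge this flask by its charge of incoming ligand, the limiting reagent here, and not by its clock.

- west: starting complex 2 M; incoming ligand 2 M; run made earlier
- flask: starting complex 2.0 M; incoming ligand 1.40 M; time 2.0 min

west run (percent of the starting complex charged)

| time / s | starting complex / % | complex with two exchanged / % |
|---|---|---|
| 10.0 | 66.4 | 6.9 |
| 20.0 | 59.8 | 9.8 |
| 30.0 | 58.7 | 8.7 |
| 50.0 | 56.0 | 9.1 |
| 80.0 | 55.9 | 8.1 |
| 90.0 | 56.0 | 7.0 |

(scatter of a reading: 0.5 percentage points)

- the numbers in the tables scatter by 0.5 percentage points (one standard deviation)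
- the earlier runs do not show how much of incoming ligand is bound; that part of a forecast is a guess
- no earlier run changes the charge of incoming ligand; that part of a forecast is a guess

* part of the starting complex that has reacted at 2.0 min
* share of the unused incoming ligand that is free and not bound as idle adduct, at 2.0 min

1. The west run is the near neighbour: it had the same 2 M of starting complex, but 2 M of incoming ligand against 1.40 M in the flask. Its starting complex stood level near 56.0% from 50.0 s on, earlier than 2.0 min, so I expected the flask to have stopped by then too.

2. From its readings I reckoned about 1.04 M of exchanges in the west run. I supposed that each leaving ligand set free bound one incoming ligand as idle adduct at once. Each exchange then cost two incoming ligands, 2.08 M in all, close to the charge. So the two flasks should end where their charges of incoming ligand put them.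

3. I therefore carried the stall yield, the starting complex reacted per mole of incoming ligand charged, which the west run put at 0.440. On the flask's charge it gave 30.8% reacted.

4. The forecast said 32% (26% to 38%), a little above my figure, on the ground that “the plateau should scale roughly with charge”. For the free share it guessed 15% (3% to 45%).

5. The flask gave 33.9% reacted and 18.3% free, both within those ranges, and its own stall yield was 0.484, above the west run's. At 2.00 min the flask held 0.235 M of leaving ligand beside 0.524 M of idle adduct, so my supposition held in part.

    starting complex + incoming ligand ⇌ leaving ligand + complex with one exchanged (K = 0.910, k = 0.0420 L mol⁻¹ s⁻¹)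
    complex with one exchanged + incoming ligand ⇌ leaving ligand + complex with two exchanged (K = 0.270, k = 0.0460 L mol⁻¹ s⁻¹)
    leaving ligand + incoming ligand ⇌ idle adduct, settled at all times (K = 19.0 L mol⁻¹)

By forward rates alone, the first exchange drew incoming ligand 5.0 times as fast as the second at 0.0743 min, and still twice as fast at 2.00 min. The flask then held 29.8% complex with one exchanged against 4.05% complex with two exchanged. A charge of 1.68 M of incoming ligand moved the reacted part up by 5 points, above the forecast's high end. With 1.2 M of starting complex and the same 1.40 M of incoming ligand, the stall yield gave 51.4%, and that flask computed to 49.5%.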